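**Strategy.** Everything rests on disconnecting the two C–O bonds at C1 and C4 of the cyclohexenone ring (C1 ketone, C2 amide-bearing carbon, C3 vinylic CH, C4 carbinol, C5/C6 oxirane carbons). The feature exploited is the 1,4-dioxygenation pattern of this ring: the C1 carbonyl and the C4 tertiary hydroxyl flank the C2=C3 double bond, and the C4 hydroxyl is trans to the C5–C6 oxirane. Singlet oxygen adds across C1/C4 of a cyclohexa-1,3-diene anti to a cis-fused acetonide, and amine-induced opening of the endoperoxide delivers ketone, carbinol and the C4 configuration in one operation. The precursor is the acetonide of the bromobenzene-derived (1S,2S)-cis-dihydrodiol bearing the ethyl pentanoate chain at C4.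

Key step: step 3

**Remarks**
- The ring numbering above is kept for all six-membered-ring intermediates; C6 is the oxygenated carbon next to C1.
- Stereochemical bookkeeping: the (1S,2S)-diol carries both oxygens on the ring face that the oxirane occupies in the target. The side chain is (2E,4S,6R) with syn methyl groups, so it maps onto the meso anhydride after desymmetrisation.
- The ethyl ester of the stock organozinc reagent is kept as the spectator group. To make this safe, the oxirane is closed in ethanol (no ester scrambling) and the ester is cleaved last by an esterase at neutral pH, not by hydroxide.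
- Assumption: the Pseudomonas lipase acetylates the hydroxymethyl arm on the S-configured carbon of the meso diol, the usual preference for 2-methyl-branched primary alcohols.

**Route**

Step 1
Reactants: 1 (1S,2S)-3-bromocyclohexa-3,5-diene-1,2-diol; 2 2,2-dimethoxypropane
Product: 3 (3aS,7aS)-4-bromo-2,2-dimethyl-3a,7a-dihydro-1,3-benzodioxole
Conditions: 2,2-dimethoxypropane, p-TsOH·H2O (cat.), acetone, 0 °C → rt; used without storage
Reagents that add atoms: 2,2-dimethoxypropane (compound 2), COC(C)(C)OC
Why: Acid-catalysed transketalisation (acetonide formation) of the cis-1,2-diol should give the cis-fused dioxolane without touching either stereocentre, and the short cold contact avoids acid-induced dehydration to a bromophenol.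

Step 2
Reactants: 3 (3aS,7aS)-4-bromo-2,2-dimethyl-3a,7a-dihydro-1,3-benzodioxole; 4 (5-ethoxy-5-oxopentyl)zinc bromide
Product: 5 ethyl 5-[(3aR,7aS)-2,2-dimethyl-3a,7a-dihydro-1,3-benzodioxol-4-yl]pentanoate
Conditions: PdCl2(dppf)·CH2Cl2 (5 mol%), THF, rt → 45 °C
Reagents that add atoms: (5-ethoxy-5-oxopentyl)zinc bromide (compound 4), CCOC(=O)CCCC[Zn]Br
Why: Negishi sp2–sp3 coupling (oxidative addition of the alkenyl bromide to zerovalent palladium, transmetalation from the ester-tolerant alkylzinc, reductive elimination favoured over β-hydride elimination by the wide-bite-angle dppf ligand) should install the chain at C4 with both stereocentres untouched.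

Step 3
Reactants: 5 ethyl 5-[(3aR,7aS)-2,2-dimethyl-3a,7a-dihydro-1,3-benzodioxol-4-yl]pentanoate
Product: 7 ethyl 5-[(3aS,4S,7aR)-4-hydroxy-2,2-dimethyl-7-oxo-3a,4,7,7a-tetrahydro-1,3-benzodioxol-4-yl]pentanoate (C4 hydroxyl anti to the acetonide), via endoperoxide 6 (not isolated)
Conditions: O2, tetraphenylporphyrin (cat.), visible light, CH2Cl2, −30 °C; then Et3N, 0 °C → rt
Reagents that add atoms: dioxygen, O=O
Why: Tetraphenylporphyrin-sensitised singlet oxygen should add suprafacially across C1 and C4 of the ring-locked s-cis diene in a [4+2] cycloaddition to give endoperoxide 6, and triethylamine then removes the only hydrogen on a peroxide-bearing carbon (C1–H), which breaks the O–O bond and leaves the C1 ketone and the C4 hydroxyl (Kornblum–DeLaMare rearrangement). The closest known reaction type is the photooxygenation of arene cis-dihydrodiol acetonides followed by base-induced isomerisation of the endoperoxide to a 4-hydroxycyclohex-2-enone. The only ring closed is the transient six-membered 1,2-dioxine ring of 6, formed by the concerted cycloaddition and opened again in the same flask, so the isolated product gains no ring. The new stereocentre C4 is set in the cycloaddition by the cis-fused isopropylidene ketal, which shields its own face so that oxygen bonds to the opposite face, and it is kept because the C4–O bond is not broken afterwards. The step needs facial selectivity (secured by the ketal), a single direction of endoperoxide opening (secured because C4 is fully substituted and has no proton to lose) and cycloaddition in preference to the ene reaction at the allylic CH2 of the chain (secured by the cisoid cyclic diene and the low temperature).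

Step 4
Reactants: 7 ethyl 5-[(3aS,4S,7aR)-4-hydroxy-2,2-dimethyl-7-oxo-3a,4,7,7a-tetrahydro-1,3-benzodioxol-4-yl]pentanoate
Product: 8 ethyl 5-[(3aS,4S,7aR)-4-hydroxy-6-iodo-2,2-dimethyl-7-oxo-3a,4,7,7a-tetrahydro-1,3-benzodioxol-4-yl]pentanoate
Conditions: I2, pyridine/CH2Cl2 (1:1), 0 °C → rt
Reagents that add atoms: iodine, II
Why: α-Iodination of the enone by the pyridine addition–iodination–elimination sequence (Baylis–Hillman-type mechanism) should place iodine only at C2, and the tertiary alcohol, ketal and ester are inert to I2/pyridine.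

Step 5
Reactants: 9 meso-2,4-dimethylglutaric anhydride
Product: 10 meso-(2R,4S)-2,4-dimethylpentane-1,5-diol
Conditions: LiAlH4, THF, 0 °C → reflux; then H2O
Reagents that add atoms: none
Why: Hydride reduction of the cyclic anhydride with LiAlH4 should give the diol, and the two methyl-bearing carbons are not involved, so the meso relationship is kept.

Step 6
Reactants: 10 meso-(2R,4S)-2,4-dimethylpentane-1,5-diol
Product: 11 (2R,4S)-5-acetoxy-2,4-dimethylpentan-1-ol [= (2S,4R)-5-hydroxy-2,4-dimethylpentyl acetate]
Conditions: vinyl acetate, lipase from Pseudomonas fluorescens, THF, rt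
Reagents that add atoms: vinyl acetate, C=COC(C)=O
Why: Lipase-catalysed enantiotopos-selective transesterification (desymmetrisation of a meso diol) with the irreversible acyl donor vinyl acetate should acylate the arm on the S-configured carbon, which fixes the absolute sense of both methyl-bearing centres.

Step 7
Reactants: 11 (2R,4S)-5-acetoxy-2,4-dimethylpentan-1-ol
Product: 12 (2S,4R)-2,4-dimethyl-5-oxopentyl acetate
Conditions: Dess–Martin periodinane, CH2Cl2, 0 °C → rt; crude aldehyde used at once
Reagents that add atoms: none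
Why: Dess–Martin oxidation of the primary alcohol under non-basic conditions should give the aldehyde without epimerising the α-methyl centre and without touching the acetate.

Step 8
Reactants: 12 (2S,4R)-2,4-dimethyl-5-oxopentyl acetate; 13 isopropyltriphenylphosphonium iodide
Product: 15 (2S,4R)-2,4,6-trimethylhept-5-en-1-ol, via alkenyl acetate 14 (not isolated)
Conditions: i-PrPPh3I, n-BuLi, THF, 0 °C; 12, −78 °C → rt; then MeOH, K2CO3 (cat.), rt
Reagents that add atoms: isopropyltriphenylphosphonium iodide (compound 13), CC(C)[P+](c1ccccc1)(c1ccccc1)c1ccccc1.[I-]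
Why: Wittig olefination with the non-stabilised isopropylidene ylide should build the trisubstituted C=C bond (no E/Z issue, since the ylide carbon carries two methyl groups) at low temperature without epimerising the α-centre, and carbonate-catalysed methanolysis then removes the acetate in the same flask.

Step 9
Reactants: 15 (2S,4R)-2,4,6-trimethylhept-5-en-1-ol
Product: 16 (2S,4R)-2,4,6-trimethylhept-5-enal
Conditions: Dess–Martin periodinane, CH2Cl2, 0 °C → rt; crude aldehyde used at once
Reagents that add atoms: none
Why: Dess–Martin oxidation as in step 7 should leave the isolated trisubstituted alkene alone and preserve the α-stereocentre under the non-basic conditions.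

Step 10
Reactants: 16 (2S,4R)-2,4,6-trimethylhept-5-enal; 17 diethyl (2-amino-2-oxoethyl)phosphonate
Product: 18 (2E,4S,6R)-4,6,8-trimethylnona-2,7-dienamide
Conditions: LiCl, DBU, MeCN, 0 °C → rt
Reagents that add atoms: diethyl (2-amino-2-oxoethyl)phosphonate (compound 17), CCOP(=O)(CC(N)=O)OCC
Why: Horner–Wadsworth–Emmons olefination under mild LiCl/amine (Masamune–Roush) conditions should give the E-alkene from the stabilised phosphonate anion under thermodynamic control, is weakly basic enough to spare the α-methyl centre, and brings in the primary amide directly.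

Step 11
Reactants: 8 ethyl 5-[(3aS,4S,7aR)-4-hydroxy-6-iodo-2,2-dimethyl-7-oxo-3a,4,7,7a-tetrahydro-1,3-benzodioxol-4-yl]pentanoate; 18 (2E,4S,6R)-4,6,8-trimethylnona-2,7-dienamide
Product: 19 ethyl 5-[(3aS,4S,7aR)-4-hydroxy-2,2-dimethyl-7-oxo-6-{[(2E,4S,6R)-4,6,8-trimethylnona-2,7-dienoyl]amino}-3a,4,7,7a-tetrahydro-1,3-benzodioxol-4-yl]pentanoate
Conditions: CuI (10 mol%), N,N'-dimethylethylenediamine (20 mol%), K2CO3, toluene, 60 °C
Reagents that add atoms: none
Why: Goldberg-type copper-catalysed N-vinylation of a primary amide by an α-iodoenone (oxidative addition of the C2–I bond to a diamine-ligated monovalent copper amidate, then reductive elimination) should form the C2–N bond without moving the double bond, and the weak carbonate base and moderate temperature spare the ketal, ester and tertiary alcohol.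

Step 12
Reactants: 19 the acetonide-protected amide from step 11
Product: 20 ethyl 5-[(1S,5R,6S)-1,5,6-trihydroxy-4-oxo-3-{[(2E,4S,6R)-4,6,8-trimethylnona-2,7-dienoyl]amino}cyclohex-2-en-1-yl]pentanoate (secondary hydroxyls at C5 and C6 cis to each other, trans to the C4 hydroxyl)
Conditions: TFA/H2O (9:1), CH2Cl2, 0 °C
Reagents that add atoms: none
Why: Acid-catalysed hydrolysis of the isopropylidene ketal (acetal hydrolysis) should free the cis-diol without touching a stereocentre, and at 0 °C the ethyl ester, the electron-poor 2-amidoenone and the trisubstituted alkene should survive.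

Step 13
Reactants: 20 the C4,C5,C6-triol ethyl ester from step 12
Product: 23 ethyl 5-[(1R,5S,6S)-5-hydroxy-2-oxo-3-{[(2E,4S,6R)-4,6,8-trimethylnona-2,7-dienoyl]amino}-7-oxabicyclo[4.1.0]hept-3-en-5-yl]pentanoate, via cyclic orthoester 21 (not isolated), via trans-bromo acetate 22 (not isolated)
Conditions: MeC(OMe)3, pyridinium p-toluenesulfonate (cat.), CH2Cl2, rt; AcBr, CH2Cl2, 0 °C; K2CO3, EtOH, 0 °C
Reagents that add atoms: none
Why: The one-pot orthoester route from a cis-diol to an oxirane should proceed with net retention, since acetyl bromide ionises the cyclic orthoester to an acetoxonium ion, bromide opens it by SN2 at C6 (activated by the ketone, whereas C5 is neopentyl-like; the other regioisomer would converge on the same oxirane), and ethanolysis of the acetate releases the C5 alkoxide, which displaces bromide in a second SN2 (3-exo-tet), so the oxirane ends on the face the diol occupied, anti to the C4 hydroxyl.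

Step 14
Reactants: 23 the epoxyquinol ethyl ester from step 13
Product: 24 5-[(1R,5S,6S)-5-hydroxy-2-oxo-3-{[(2E,4S,6R)-4,6,8-trimethylnona-2,7-dienoyl]amino}-7-oxabicyclo[4.1.0]hept-3-en-5-yl]pentanoic acid (CNP0110221.3)
Conditions: pig liver esterase, pH 7.2 phosphate buffer/acetone (9:1), 30 °C; work-up at pH 4–5
Reagents that add atoms: water, O
Why: Enzymatic ester hydrolysis (serine esterase, acyl-enzyme mechanism) at neutral pH should cleave the unhindered ethyl ester while the base-sensitive epoxy ketone, the enamide and the tertiary alcohol are left alone and no stereocentre is affected.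

**Compound list**

1 | (1S,2S)-3-bromocyclohexa-3,5-diene-1,2-diol | BrC1=CC=C[C@H](O)[C@@H]1O | starting material
2 | 2,2-dimethoxypropane | COC(C)(C)OC | starting material
3 | (3aS,7aS)-4-bromo-2,2-dimethyl-3a,7a-dihydro-1,3-benzodioxole | BrC1=CC=C[C@@H]2OC(C)(C)O[C@H]12 | intermediate
4 | (5-ethoxy-5-oxopentyl)zinc bromide | CCOC(=O)CCCC[Zn]Br | starting material
5 | ethyl 5-[(3aR,7aS)-2,2-dimethyl-3a,7a-dihydro-1,3-benzodioxol-4-yl]pentanoate | CCOC(=O)CCCCC1=CC=C[C@@H]2OC(C)(C)O[C@H]12 | intermediate
6 | endoperoxide of 5: acetonide-fused 2,3-dioxabicyclo[2.2.2]oct-5-ene, peroxide bridge across C1/C4 on the face opposite the ketal, chain on the C4 bridgehead | C1=C[C@]2(CCCCC(=O)OCC)OO[C@H]1[C@@H]1OC(C)(C)O[C@H]21 | intermediate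
7 | ethyl 5-[(3aS,4S,7aR)-4-hydroxy-2,2-dimethyl-7-oxo-3a,4,7,7a-tetrahydro-1,3-benzodioxol-4-yl]pentanoate | C1=C[C@@](O)(CCCCC(=O)OCC)[C@H]2OC(C)(C)O[C@H]2C1=O | intermediate
8 | ethyl 5-[(3aS,4S,7aR)-4-hydroxy-6-iodo-2,2-dimethyl-7-oxo-3a,4,7,7a-tetrahydro-1,3-benzodioxol-4-yl]pentanoate | IC1=C[C@@](O)(CCCCC(=O)OCC)[C@H]2OC(C)(C)O[C@H]2C1=O | intermediate
9 | meso-2,4-dimethylglutaric anhydride | C[C@H]1C[C@@H](C)C(=O)OC1=O | starting material
10 | meso-(2R,4S)-2,4-dimethylpentane-1,5-diol | OC[C@H](C)C[C@H](C)CO | intermediate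
11 | (2R,4S)-5-acetoxy-2,4-dimethylpentan-1-ol | OC[C@H](C)C[C@H](C)COC(C)=O | intermediate
12 | (2S,4R)-2,4-dimethyl-5-oxopentyl acetate | O=C[C@H](C)C[C@H](C)COC(C)=O | intermediate
13 | isopropyltriphenylphosphonium iodide | CC(C)[P+](c1ccccc1)(c1ccccc1)c1ccccc1.[I-] | starting material
14 | (2S,4R)-2,4,6-trimethylhept-5-en-1-yl acetate | CC(C)=C[C@H](C)C[C@H](C)COC(C)=O | intermediate
15 | (2S,4R)-2,4,6-trimethylhept-5-en-1-ol | CC(C)=C[C@H](C)C[C@H](C)CO | intermediate
16 | (2S,4R)-2,4,6-trimethylhept-5-enal | CC(C)=C[C@H](C)C[C@H](C)C=O | intermediate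
17 | diethyl (2-amino-2-oxoethyl)phosphonate | CCOP(=O)(CC(N)=O)OCC | starting material
18 | (2E,4S,6R)-4,6,8-trimethylnona-2,7-dienamide | CC(C)=C[C@H](C)C[C@H](C)/C=C/C(N)=O | intermediate
19 | ethyl 5-[(3aS,4S,7aR)-4-hydroxy-2,2-dimethyl-7-oxo-6-{[(2E,4S,6R)-4,6,8-trimethylnona-2,7-dienoyl]amino}-3a,4,7,7a-tetrahydro-1,3-benzodioxol-4-yl]pentanoate | CC(C)=C[C@H](C)C[C@H](C)/C=C/C(=O)NC1=C[C@@](O)(CCCCC(=O)OCC)[C@H]2OC(C)(C)O[C@H]2C1=O | intermediate
20 | ethyl 5-[(1S,5R,6S)-1,5,6-trihydroxy-4-oxo-3-{[(2E,4S,6R)-4,6,8-trimethylnona-2,7-dienoyl]amino}cyclohex-2-en-1-yl]pentanoate | CC(C)=C[C@H](C)C[C@H](C)/C=C/C(=O)NC1=C[C@@](O)(CCCCC(=O)OCC)[C@@H](O)[C@@H](O)C1=O | intermediate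
21 | cyclic orthoester of 20: 2-methoxy-2-methyl-1,3-dioxolane fused at C5/C6, both epimers at the orthoester carbon | CC(C)=C[C@H](C)C[C@H](C)/C=C/C(=O)NC1=C[C@@](O)(CCCCC(=O)OCC)[C@H]2OC(C)(OC)O[C@H]2C1=O | intermediate
22 | trans-bromo acetate: C5 acetate on the original diol face, C6 bromide on the face of the C4 hydroxyl | CC(C)=C[C@H](C)C[C@H](C)/C=C/C(=O)NC1=C[C@@](O)(CCCCC(=O)OCC)[C@@H](OC(C)=O)[C@H](Br)C1=O | intermediate
23 | ethyl 5-[(1R,5S,6S)-5-hydroxy-2-oxo-3-{[(2E,4S,6R)-4,6,8-trimethylnona-2,7-dienoyl]amino}-7-oxabicyclo[4.1.0]hept-3-en-5-yl]pentanoate | CC(C)=C[C@H](C)C[C@H](C)/C=C/C(=O)NC1=C[C@@](O)(CCCCC(=O)OCC)[C@H]2O[C@H]2C1=O | intermediate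
24 | 5-[(1R,5S,6S)-5-hydroxy-2-oxo-3-{[(2E,4S,6R)-4,6,8-trimethylnona-2,7-dienoyl]amino}-7-oxabicyclo[4.1.0]hept-3-en-5-yl]pentanoic acid | CC(C)=C[C@H](C)C[C@H](C)/C=C/C(=O)NC1=C[C@@](O)(CCCCC(=O)O)[C@H]2O[C@H]2C1=O | target

**Step count**

- Total: 14 steps (core line: steps 1–4 and 11–14; side-chain line: steps 5–10).
- Longest linear sequence: 10 steps, from meso anhydride 9 (steps 5–10, then 11–14).

**Steps most likely to fail, with fallbacks**

1. Step 11. The conjugated primary amide may be vinylated too slowly, so that reductive loss of iodine or carbonate-induced β-elimination of the C5 ketal oxygen (followed by aromatisation) takes over. The fallback sets out from 8 (acyl partner from 16) and returns at 19. It introduces nitrogen first and acylates afterwards. Compound 8 is treated with NaN3 under CuI/sodium ascorbate/N,N'-dimethylethylenediamine catalysis (EtOH–H2O, rt, no carbonate base) to give ethyl 5-[(3aS,4S,7aR)-6-azido-4-hydroxy-2,2-dimethyl-7-oxo-3a,4,7,7a-tetrahydro-1,3-benzodioxol-4-yl]pentanoate F1. Staudinger reduction (PPh3, THF–H2O) gives the corresponding 6-amino enone F2. In parallel, aldehyde 16 is converted by Horner–Wadsworth–Emmons olefination with triethyl phosphonoacetate (LiCl, DBU, MeCN) into ethyl (2E,4S,6R)-4,6,8-trimethylnona-2,7-dienoate F3, saponified (LiOH, THF–H2O) to (2E,4S,6R)-4,6,8-trimethylnona-2,7-dienoic acid F4, and turned with oxalyl chloride/cat. DMF into (2E,4S,6R)-4,6,8-trimethylnona-2,7-dienoyl chloride F5. N-Acylation of F2 with F5 (pyridine, CH2Cl2, 0 °C) should give 19.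

2. Step 13. The acetoxonium stage may go astray through participation of the C4 hydroxyl or addition of adventitious HBr to the isobutenyl group. In the base stage, E1cB loss of the C5 acetate or Payne-type migration of the oxirane towards the C4 alkoxide can compete with ring closure. The fallback sets out from 20 and returns at 23. It carries out the double inversion stepwise without an acetoxonium ion. The C6 hydroxyl (the C5 hydroxyl is shielded by the fully substituted C4) is sulfonylated with MsCl/2,4,6-collidine (CH2Cl2, −20 °C) to give the C6 methanesulfonate of 20 F6. LiBr in acetone displaces the α-keto sulfonate by SN2 to give the trans-bromohydrin (6-bromo, 5-hydroxy) F7. K2CO3 in EtOH at 0 °C then closes F7 to 23.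

3. Step 3. The endoperoxide may be consumed by paths other than the amine-induced opening: thermal rearrangement to a bis-epoxide, base-induced elimination of the ketal oxygen from the newly formed α-alkoxy ketone, or ene-type hydroperoxidation at the chain during a slow cycloaddition. The fallback sets out from 5 and returns at 7. The photooxygenation is run as before, but endoperoxide 6 is reduced in the cold with thiourea (MeOH, −30 °C → rt) to ethyl 5-[(3aS,4S,7R,7aS)-4,7-dihydroxy-2,2-dimethyl-3a,4,7,7a-tetrahydro-1,3-benzodioxol-4-yl]pentanoate F8 (cis-ene-1,4-diol, both hydroxyls anti to the ketal). The secondary allylic C1 carbinol of F8 is then oxidised selectively with MnO2 (CH2Cl2, rt) to give 7; the tertiary C4 carbinol cannot be oxidised.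

**Further compounds**

F1 | step 11 | ethyl 5-[(3aS,4S,7aR)-6-azido-4-hydroxy-2,2-dimethyl-7-oxo-3a,4,7,7a-tetrahydro-1,3-benzodioxol-4-yl]pentanoate | [N-]=[N+]=NC1=C[C@@](O)(CCCCC(=O)OCC)[C@H]2OC(C)(C)O[C@H]2C1=O
F2 | step 11 | ethyl 5-[(3aS,4S,7aR)-6-amino-4-hydroxy-2,2-dimethyl-7-oxo-3a,4,7,7a-tetrahydro-1,3-benzodioxol-4-yl]pentanoate | NC1=C[C@@](O)(CCCCC(=O)OCC)[C@H]2OC(C)(C)O[C@H]2C1=O
F3 | step 11 | ethyl (2E,4S,6R)-4,6,8-trimethylnona-2,7-dienoate | CC(C)=C[C@H](C)C[C@H](C)/C=C/C(=O)OCC
F4 | step 11 | (2E,4S,6R)-4,6,8-trimethylnona-2,7-dienoic acid | CC(C)=C[C@H](C)C[C@H](C)/C=C/C(O)=O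
F5 | step 11 | (2E,4S,6R)-4,6,8-trimethylnona-2,7-dienoyl chloride | CC(C)=C[C@H](C)C[C@H](C)/C=C/C(Cl)=O
F6 | step 13 | C6 methanesulfonate of triol 20 | CC(C)=C[C@H](C)C[C@H](C)/C=C/C(=O)NC1=C[C@@](O)(CCCCC(=O)OCC)[C@@H](O)[C@@H](OS(C)(=O)=O)C1=O
F7 | step 13 | trans-bromohydrin (6-bromo, 5-hydroxy; bromine on the face of the C4 hydroxyl) | CC(C)=C[C@H](C)C[C@H](C)/C=C/C(=O)NC1=C[C@@](O)(CCCCC(=O)OCC)[C@@H](O)[C@H](Br)C1=O
F8 | step 3 | ethyl 5-[(3aS,4S,7R,7aS)-4,7-dihydroxy-2,2-dimethyl-3a,4,7,7a-tetrahydro-1,3-benzodioxol-4-yl]pentanoate | C1=C[C@@](O)(CCCCC(=O)OCC)[C@H]2OC(C)(C)O[C@H]2[C@@H]1O
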